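**Retrosynthetic overview**

- The strategy rests on the unbranched, heteroatom-free nonadecyl chain on C3 of the pyrrole ring. It is cut between chain carbons 2 and 3 (counted from the ring) into a 2-(pyrrol-3-yl)ethyl radical and an n-heptadecyl radical, which come from pyrrolylpropanoic acid 8 and stearic acid 9 in a mixed Kolbe electrolysis.
- Acid 8 is traced to the N-tosyl 3-bromopyrrole ester 4 by a Heck reaction with benzyl acrylate, followed by one hydrogenation that saturates the side chain and frees the acid. Bromide 4 comes from commercial bromopyrrole ester 1 and TsCl.
- No ring is formed: the pyrrole ring is bought intact. The N-tosyl group, together with the 2-ester, shields the ring at the anode and is removed last with NaOMe in methanol.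

Key step: step 4

Remark: the target has no stereocentre, so no configuration has to be set. The acrylate is used as its benzyl ester so that a single hydrogenation both saturates the side chain and liberates the acid.

**Route**

Step 1
Reactants: 1 methyl 3-bromo-1H-pyrrole-2-carboxylate; 2 4-methylbenzenesulfonyl chloride
Product: 4 methyl 3-bromo-1-(4-methylphenylsulfonyl)-1H-pyrrole-2-carboxylate, via sodium pyrrolide 3 (not isolated)
Conditions: NaH, THF, 0 °C; then TsCl, 0 °C to rt
Reagents that add atoms: none
Why: N-sulfonylation, in which NaH removes the acidic N–H (the anion is stabilised by the 2-ester) and the pyrrolide nitrogen attacks the sulfonyl chloride at sulfur.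

Step 2
Reactants: 4 methyl 3-bromo-1-(4-methylphenylsulfonyl)-1H-pyrrole-2-carboxylate; 5 benzyl acrylate
Product: 6 benzyl (E)-3-[2-(methoxycarbonyl)-1-(4-methylphenylsulfonyl)-1H-pyrrol-3-yl]prop-2-enoate
Conditions: Pd(OAc)2 (5 mol %), P(o-tol)3 (10 mol %), NaOAc, DMF, 110 °C
Reagents that add atoms: none
Why: Mizoroki–Heck reaction, in which zerovalent palladium formed in the flask inserts into the C3–Br bond (activated by the neighbouring ester and the N-sulfonyl group), adds syn across the acrylate at its unsubstituted terminus and leaves by syn β-hydride elimination to give the E-alkene, whose geometry is erased in step 3.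

Step 3
Reactants: 6 benzyl (E)-3-[2-(methoxycarbonyl)-1-(4-methylphenylsulfonyl)-1H-pyrrol-3-yl]prop-2-enoate
Product: 8 3-[2-(methoxycarbonyl)-1-(4-methylphenylsulfonyl)-1H-pyrrol-3-yl]propanoic acid, via saturated benzyl ester 7 (not isolated)
Conditions: H2 (1 atm), 10% Pd/C, EtOAc/MeOH, rt
Reagents that add atoms: none
Why: Catalytic hydrogenation saturates the conjugated C=C and then hydrogenolyses the benzylic C–O bond in the same flask, while the aromatic N-sulfonyl pyrrole and the methyl ester should be inert at 1 atm and rt.

Step 4
Reactants: 8 3-[2-(methoxycarbonyl)-1-(4-methylphenylsulfonyl)-1H-pyrrol-3-yl]propanoic acid; 9 stearic acid (5 equiv)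
Product: 10 methyl 3-nonadecyl-1-(4-methylphenylsulfonyl)-1H-pyrrole-2-carboxylate
Conditions: Pt anode, Pt cathode, undivided cell, KOH (0.1 equiv per CO2H), MeOH, 45–50 °C, ca. 0.25 A cm−2, stopped while still weakly acidic
Reagents that add atoms: none
Why: Mixed Kolbe electrolysis: both carboxylates are oxidised by one electron at the Pt anode to acyloxy radicals that lose CO2, and the primary 2-(pyrrol-3-yl)ethyl and n-heptadecyl radicals, born side by side in the carboxylate layer at high current density, combine to form the bond between chain carbons 2 and 3, while the cathode reduces acid protons to H2 and so keeps the carboxylate concentration constant. The closest known reaction type is the crossed Kolbe coupling of a functionalised alkanoic acid (a half ester or a 3-arylpropanoic acid) with an excess of a fatty acid. No ring is closed and no stereocentre is formed. The step needs cross-coupling over homo-coupling, which the five-fold excess of cheap 9 secures statistically, the symmetrical hydrocarbon from 9 being removed on silica. It also needs radical combination over further oxidation to a cation, which is secured because the radical from 8 is primary and two carbons away from the ring, hence without benzylic-type stabilisation, and because smooth Pt, weakly acidic methanol and high current density favour the radical path. The pyrrole ring should survive because the N-sulfonyl and 2-ester groups raise its oxidation potential, and the sulfonamide should survive because the base stays bound as carboxylate as long as free acid remains.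

Step 5
Reactants: 10 methyl 3-nonadecyl-1-(4-methylphenylsulfonyl)-1H-pyrrole-2-carboxylate
Product: 11 methyl 3-nonadecyl-1H-pyrrole-2-carboxylate
Conditions: NaOMe (5 equiv), MeOH/THF, rt to 40 °C; then aq. NH4Cl
Reagents that add atoms: none
Why: Nucleophilic N-desulfonylation, in which methoxide attacks the sulfonyl sulfur and expels the ester-stabilised pyrrolide, the methyl ester can only exchange with itself in methanol, and the excess methoxide demethylates the sulfonate ester so formed, so that no methylating agent is left.

**Compound list**

1 | methyl 3-bromo-1H-pyrrole-2-carboxylate | COC(=O)c1[nH]ccc1Br | starting material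
2 | 4-methylbenzenesulfonyl chloride | Cc1ccc(cc1)S(Cl)(=O)=O | starting material
3 | sodium 3-bromo-2-(methoxycarbonyl)pyrrol-1-ide | [Na+].COC(=O)c1[n-]ccc1Br | intermediate
4 | methyl 3-bromo-1-(4-methylphenylsulfonyl)-1H-pyrrole-2-carboxylate | COC(=O)c1c(Br)ccn1S(=O)(=O)c1ccc(C)cc1 | intermediate
5 | benzyl acrylate | C=CC(=O)OCc1ccccc1 | starting material
6 | benzyl (E)-3-[2-(methoxycarbonyl)-1-(4-methylphenylsulfonyl)-1H-pyrrol-3-yl]prop-2-enoate | COC(=O)c1c(/C=C/C(=O)OCc2ccccc2)ccn1S(=O)(=O)c1ccc(C)cc1 | intermediate
7 | benzyl 3-[2-(methoxycarbonyl)-1-(4-methylphenylsulfonyl)-1H-pyrrol-3-yl]propanoate | COC(=O)c1c(CCC(=O)OCc2ccccc2)ccn1S(=O)(=O)c1ccc(C)cc1 | intermediate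
8 | 3-[2-(methoxycarbonyl)-1-(4-methylphenylsulfonyl)-1H-pyrrol-3-yl]propanoic acid | COC(=O)c1c(CCC(=O)O)ccn1S(=O)(=O)c1ccc(C)cc1 | intermediate
9 | stearic acid (octadecanoic acid) | CCCCCCCCCCCCCCCCCC(=O)O | starting material
10 | methyl 3-nonadecyl-1-(4-methylphenylsulfonyl)-1H-pyrrole-2-carboxylate | CCCCCCCCCCCCCCCCCCCc1ccn(S(=O)(=O)c2ccc(C)cc2)c1C(=O)OC | intermediate
11 | methyl 3-nonadecyl-1H-pyrrole-2-carboxylate | CCCCCCCCCCCCCCCCCCCc1cc[nH]c1C(=O)OC | target

**Step count**

Total: 5 steps. Longest linear sequence: 5 steps (1 → 4 → 6 → 8 → 10 → 11).

**Steps most likely to fail, with fallbacks**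

1. Step 4 (mixed Kolbe electrolysis).
   - What may go wrong: homo-coupling may outrun cross-coupling; the anode may be passivated by hydrocarbon that separates from the warm methanol; the pyrrolylethyl radical may be oxidised further to a cation; the ring may be attacked anodically; the tosyl group may be lost if the solution is allowed to turn basic.
   - Fallback: it sets out from bromide 4 and comes back at 10, and attaches the whole chain by cross-coupling. Commercial 1-nonadecene (C=CCCCCCCCCCCCCCCCCC) would be hydroborated with 9-BBN-H in THF at rt to give B-nonadecyl-9-borabicyclo[3.3.1]nonane F1. This borane would then be joined to 4 in a B-alkyl Suzuki–Miyaura coupling (PdCl2(dppf), aq. K3PO4, THF/DMF, 60 °C) to give 10. Any loss of the tosyl group under the aqueous base would only deliver 11 one step early.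

2. Step 2 (Heck reaction).
   - What may go wrong: oxidative addition at the ortho-substituted C3–Br bond may be slow, so that protodebromination, palladium black formation or thermal loss of the tosyl group at 110 °C take over.
   - Fallback: it sets out from 4 and comes back at 7, and brings in the saturated three-carbon unit directly. Commercial benzyl 3-bromopropanoate would be treated with Zn dust and LiCl in THF to give (3-benzyloxy-3-oxopropyl)zinc bromide F2. Negishi coupling of this homoenolate with 4 (Pd(OAc)2, SPhos, THF, 50 °C) should give the saturated benzyl ester 7, which is isolated in this variant and hydrogenolysed to 8 under the conditions of step 3.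

3. Step 5 (removal of the tosyl group).
   - What may go wrong: methyl transfer from the sulfonate ester to the freed pyrrole nitrogen may occur before the excess methoxide has consumed that ester, and cleavage may stay incomplete because the waxy substrate dissolves poorly in methanol.
   - Fallback: it sets out from 10 and comes back at 11, and replaces nucleophilic attack at sulfur by single-electron reductive cleavage of the N–S bond. Mg turnings in MeOH/THF at rt (with sonication) should release the sulfinate and the pyrrole without forming any methylating agent; the methyl ester is again safe in methanol. No new compound arises on this path (F0).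

**Further compounds**

F1 | step 4 | B-nonadecyl-9-borabicyclo[3.3.1]nonane | CCCCCCCCCCCCCCCCCCCB1C2CCCC1CCC2
F2 | step 2 | (3-benzyloxy-3-oxopropyl)zinc bromide | O=C(CC[Zn]Br)OCc1ccccc1
F0 | step 5 | none | none
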